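**Retrosynthetic overview**

- The strategy rests on ring B, whose three adjacent oxygen-bearing carbons C3', C4' and C5' and allyl-bearing C1' map onto a squarate-derived cyclobutenone (C3' = carbonyl carbon, C4' = carbon carrying O–C8, C5' = methoxy carbon, C6' = the sp3 carbon) plus a penta-1,4-dien-2-yl unit (C1', C2').
- Last operations: removal of the ring A silyl group and O-methylation at C3'. Before that, ring B is disconnected at C6'–C1' (Stille coupling) and C2'–C3' (six-electron closure of a dienylketene), giving 4-chlorocyclobutenone 15 and dienylstannane 19.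
- 15 comes from dimethyl squarate by exchange of one methoxy group for the C8 alkoxide (the C8–O bond is never broken, so configuration is retained), sterically controlled mono-reduction and chlorination.
- Alcohol 10 (7S,8S): C8 comes from ethyl (S)-lactate; C7 is set by Felkin–Anh reduction of the aryl ketone made from the ring A aryllithium and the lactate Weinreb amide.
- Ring order: ring A and the four-membered ring are purchased; ring B is the only ring built, in step 13.

Key step: step 13

Remark on the chemistry: lignan numbering is used (ring A C1–C6, chain C7–C9, ring B primed). Cyclobutenones 14, 15 and 20 are carried as mixtures of epimers at the sp3 ring carbon, because that carbon becomes the aromatic C6'–H.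

**Route**

Step 1
Reactants: 1 4-bromo-2-methoxyphenol
Product: 2 (4-bromo-2-methoxyphenoxy)triisopropylsilane
Conditions: iPr3SiCl, imidazole, DMF, rt
Reagents that add atoms: triisopropylsilyl chloride, CC(C)[Si](Cl)(C(C)C)C(C)C
Why: Imidazole-promoted O-silylation of a phenol (silyl ether protection) should mask the ring A hydroxyl as a bulky silyl ether that tolerates the later organolithium, hydride, alkoxide and palladium steps.

Step 2
Reactants: 3 ethyl (S)-lactate
Product: 4 (S)-2-hydroxy-N-methoxy-N-methylpropanamide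
Conditions: MeNH(OMe)·HCl, iPrMgCl, THF, –20 → 0 °C; aq. NH4Cl
Reagents that add atoms: N,O-dimethylhydroxylamine hydrochloride, CNOC.Cl
Why: Weinreb amide formation by aminolysis of the ester with the magnesium amide made in the flask is fast at low temperature and should leave the stereocenter (the future C8, S) untouched.

Step 3
Reactants: 4 (S)-2-hydroxy-N-methoxy-N-methylpropanamide
Product: 5 (S)-2-(tert-butyldimethylsilyloxy)-N-methoxy-N-methylpropanamide
Conditions: tBuMe2SiCl, imidazole, DMF, rt
Reagents that add atoms: tert-butyldimethylsilyl chloride, CC(C)(C)[Si](C)(C)Cl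
Why: Standard silyl ether protection installs a non-chelating group on O8 that should enforce Felkin–Anh control in step 5 and can later be removed without loss of the aryl silyl ether.

Step 4
Reactants: 2 (4-bromo-2-methoxyphenoxy)triisopropylsilane; 5 (S)-2-(tert-butyldimethylsilyloxy)-N-methoxy-N-methylpropanamide
Product: 7 (S)-2-(tert-butyldimethylsilyloxy)-1-(3-methoxy-4-triisopropylsilyloxyphenyl)propan-1-one, via aryllithium 6 (not isolated)
Conditions: 2, n-BuLi, THF, –78 °C; then 5, –78 → –20 °C; aq. NH4Cl
Reagents that add atoms: none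
Why: Bromine–lithium exchange followed by Weinreb ketone synthesis should stop at the ketone, because the chelated tetrahedral adduct survives until quench and so prevents over-addition and enolization at the α-stereocenter.

Step 5
Reactants: 7 (S)-2-(tert-butyldimethylsilyloxy)-1-(3-methoxy-4-triisopropylsilyloxyphenyl)propan-1-one
Product: 8 (1S,2S)-2-(tert-butyldimethylsilyloxy)-1-(3-methoxy-4-triisopropylsilyloxyphenyl)propan-1-ol
Conditions: LiBH(sec-Bu)3, THF, –78 °C; aq. NH4Cl at –78 °C
Reagents that add atoms: none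
Why: In this Felkin–Anh-controlled reduction of an α-silyloxy ketone the bulky hydride should attack anti to the C8–OSi bond and past the C8 hydrogen, so the existing 8S centre sets C7 as S (syn, threo); the cold quench avoids silyl migration in the alkoxide.

Step 6
Reactants: 8 (1S,2S)-2-(tert-butyldimethylsilyloxy)-1-(3-methoxy-4-triisopropylsilyloxyphenyl)propan-1-ol
Product: 9 tert-butyl{[(1S,2S)-1-methoxy-1-(3-methoxy-4-triisopropylsilyloxyphenyl)propan-2-yl]oxy}dimethylsilane
Conditions: Me3OBF4, 1,8-bis(dimethylamino)naphthalene, CH2Cl2, 0 °C → rt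
Reagents that add atoms: trimethyloxonium tetrafluoroborate, C[O+](C)C.F[B-](F)(F)F
Why: Meerwein methylation transfers methyl to the neutral hydroxyl by SN2 without forming an alkoxide, so 1,2-migration of the neighbouring silyl group from O8 to O7 should not occur and C7 is not touched.

Step 7
Reactants: 9 tert-butyl{[(1S,2S)-1-methoxy-1-(3-methoxy-4-triisopropylsilyloxyphenyl)propan-2-yl]oxy}dimethylsilane
Product: 10 (1S,2S)-1-methoxy-1-(3-methoxy-4-triisopropylsilyloxyphenyl)propan-2-ol
Conditions: HF·pyridine, pyridine, THF, 0 °C → rt; aq. NaHCO3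
Reagents that add atoms: none
Why: Chemoselective desilylation with buffered acidic fluoride should cleave the alkyl silyl ether much faster than the aryl triisopropylsilyl ether (the reverse of basic fluoride) and is too weakly acidic to ionize the benzylic methyl ether at C7.

Step 8
Reactants: 10 (1S,2S)-1-methoxy-1-(3-methoxy-4-triisopropylsilyloxyphenyl)propan-2-ol; 11 dimethyl squarate
Product: 13 3-methoxy-4-{[(1S,2S)-1-methoxy-1-(3-methoxy-4-triisopropylsilyloxyphenyl)propan-2-yl]oxy}cyclobut-3-ene-1,2-dione, via lithium alkoxide 12 (not isolated)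
Conditions: 10, n-BuLi (0.98 equiv), THF, –78 °C; then added to 11 (3 equiv), THF, –78 → 0 °C; aq. NH4Cl
Reagents that add atoms: none
Why: Vinylogous transesterification (addition–elimination at a squarate ester carbon) attaches O8 without breaking the C8–O bond, so C8 stays S; the excess of 11 and the lower basicity of the expelled methoxide should favour mono-exchange.

Step 9
Reactants: 13 3-methoxy-4-{[(1S,2S)-1-methoxy-1-(3-methoxy-4-triisopropylsilyloxyphenyl)propan-2-yl]oxy}cyclobut-3-ene-1,2-dione
Product: 14 4-hydroxy-3-methoxy-2-{[(1S,2S)-1-methoxy-1-(3-methoxy-4-triisopropylsilyloxyphenyl)propan-2-yl]oxy}cyclobut-2-en-1-one (both epimers at C4)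
Conditions: LiAlH(OtBu)3 (1.1 equiv), THF, –78 → –40 °C; aq. KNaC4H4O6
Reagents that add atoms: none
Why: Mono-1,2-reduction of a cyclobutenedione with a bulky alkoxyaluminium hydride should take the carbonyl flanked by the small methoxy-bearing carbon, since the branched side-chain alkoxy group shields the other carbonyl; the minor regioisomer would be removed by chromatography.

Step 10
Reactants: 14 4-hydroxy-3-methoxy-2-{[(1S,2S)-1-methoxy-1-(3-methoxy-4-triisopropylsilyloxyphenyl)propan-2-yl]oxy}cyclobut-2-en-1-one
Product: 15 4-chloro-3-methoxy-2-{[(1S,2S)-1-methoxy-1-(3-methoxy-4-triisopropylsilyloxyphenyl)propan-2-yl]oxy}cyclobut-2-en-1-one (both epimers at C4)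
Conditions: PPh3, CCl4, CH2Cl2, 0 °C → rt; used without storage
Reagents that add atoms: carbon tetrachloride, ClC(Cl)(Cl)Cl
Why: Appel chlorination of the activated allylic alcohol runs without protic acid, so the side-chain alkoxy group should not be lost by hydrolysis, and chloride capture at the hydrogen-bearing carbon is the only non-reversible outcome whether substitution is direct or through the allyl cation.

Step 11
Reactants: 16 2,3-dibromopropene
Product: 17 2-bromopenta-1,4-diene
Conditions: CH2=CHMgBr, CuI (5 mol%), THF, –20 → 0 °C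
Reagents that add atoms: vinylmagnesium bromide, C=C[Mg]Br
Why: Copper-catalysed allylic substitution by the Grignard reagent should replace only the allylic bromide, the vinylic C–Br bond being inert under these conditions.

Step 12
Reactants: 17 2-bromopenta-1,4-diene
Product: 19 tributyl(penta-1,4-dien-2-yl)stannane, via dienyl Grignard reagent 18 (not isolated)
Conditions: Mg, THF, rt → 40 °C; then Bu3SnCl, 0 °C → rt
Reagents that add atoms: tributyltin chloride, CCCC[Sn](Cl)(CCCC)CCCC
Why: Grignard formation from the 2-bromoalkene and transmetalation to tin should keep the skipped diene intact, because the alkenylmagnesium species is not basic enough to deprotonate the doubly allylic CH2.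

Step 13
Reactants: 15 4-chloro-3-methoxy-2-{[(1S,2S)-1-methoxy-1-(3-methoxy-4-triisopropylsilyloxyphenyl)propan-2-yl]oxy}cyclobut-2-en-1-one; 19 tributyl(penta-1,4-dien-2-yl)stannane
Product: 23 5-allyl-3-methoxy-2-{[(1S,2S)-1-methoxy-1-(3-methoxy-4-triisopropylsilyloxyphenyl)propan-2-yl]oxy}phenol, via coupled cyclobutenone 20 (not isolated), via dienylketene 21 (not isolated), via cyclohexadienone 22 (not isolated)
Conditions: PdCl2(PhCN)2 (5 mol%), tri(2-furyl)phosphine (10 mol%), dioxane, 50 °C; then 100 °C
Reagents that add atoms: none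
Why: The stannane first reduces PdCl2(PhCN)2 to a zerovalent palladium–tri(2-furyl)phosphine species, which inserts into the allylic, α-keto C6'–Cl bond of 15; transmetalation from tin, fast with the weakly donating furylphosphine, and reductive elimination at the hydrogen-bearing carbon form C6'–C1' (Stille coupling) and give 20. At 100 °C 20 undergoes reversible conrotatory four-electron ring opening, and only ketene 21, which has the dienyl group turned toward the ketene carbon, is consumed. Its disrotatory six-electron electrocyclization forms C2'–C3' and closes ring B as cyclohexadienone 22, which tautomerizes irreversibly to phenol 23; the closest known reaction type is the Stille coupling of 4-chlorocyclobutenones with alkenylstannanes followed by thermal dienylketene benzannulation, the same opening/closure pair that operates in the Danheiser benzannulation. No stereocenter is formed, both C–Cl epimers converge because C6' becomes aromatic, and C7 and C8 are remote and untouched. The step needs coupling at C6' and not at the alkoxy-bearing allylic terminus C4', which the crowding at C4' and the retained vinylogous-ester conjugation should secure, and it needs closure through the 1,1-disubstituted alkene, which is the only alkene conjugated with the ketene, so the allyl group must end on C1' para to O–C8.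

Step 14
Reactants: 23 5-allyl-3-methoxy-2-{[(1S,2S)-1-methoxy-1-(3-methoxy-4-triisopropylsilyloxyphenyl)propan-2-yl]oxy}phenol
Product: 24 {4-[(1S,2S)-2-(4-allyl-2,6-dimethoxyphenoxy)-1-methoxypropyl]-2-methoxyphenoxy}triisopropylsilane
Conditions: MeI, K2CO3, acetone, 50 °C
Reagents that add atoms: iodomethane, CI
Why: Williamson etherification of the only free hydroxyl (the new C3' phenol) should be clean, the aryl silyl ether being stable to anhydrous K2CO3 in acetone.

Step 15
Reactants: 24 {4-[(1S,2S)-2-(4-allyl-2,6-dimethoxyphenoxy)-1-methoxypropyl]-2-methoxyphenoxy}triisopropylsilane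
Product: 25 4-[(1S,2S)-2-(4-allyl-2,6-dimethoxyphenoxy)-1-methoxypropyl]-2-methoxyphenol (CNP0275203.1)
Conditions: Bu4NF, AcOH, THF, 0 °C
Reagents that add atoms: none
Why: Fluoride-mediated cleavage of the aryl silyl ether is fast at 0 °C, and the acetic acid buffer should prevent the liberated para-hydroxybenzyl methyl ether from expelling methoxide through a quinone methide, so C7 stays S.

**Compound list**

1 | 4-bromo-2-methoxyphenol | Oc1ccc(Br)cc1OC | starting material
2 | (4-bromo-2-methoxyphenoxy)triisopropylsilane | COc1cc(Br)ccc1O[Si](C(C)C)(C(C)C)C(C)C | intermediate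
3 | ethyl (S)-lactate | CCOC(=O)[C@H](C)O | starting material
4 | (S)-2-hydroxy-N-methoxy-N-methylpropanamide | CON(C)C(=O)[C@H](C)O | intermediate
5 | (S)-2-(tert-butyldimethylsilyloxy)-N-methoxy-N-methylpropanamide | CON(C)C(=O)[C@H](C)O[Si](C)(C)C(C)(C)C | intermediate
6 | (3-methoxy-4-triisopropylsilyloxyphenyl)lithium | [Li]c1ccc(O[Si](C(C)C)(C(C)C)C(C)C)c(OC)c1 | intermediate (not isolated)
7 | (S)-2-(tert-butyldimethylsilyloxy)-1-(3-methoxy-4-triisopropylsilyloxyphenyl)propan-1-one | C[C@H](O[Si](C)(C)C(C)(C)C)C(=O)c1ccc(O[Si](C(C)C)(C(C)C)C(C)C)c(OC)c1 | intermediate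
8 | (1S,2S)-2-(tert-butyldimethylsilyloxy)-1-(3-methoxy-4-triisopropylsilyloxyphenyl)propan-1-ol | C[C@H](O[Si](C)(C)C(C)(C)C)[C@@H](O)c1ccc(O[Si](C(C)C)(C(C)C)C(C)C)c(OC)c1 | intermediate
9 | tert-butyl{[(1S,2S)-1-methoxy-1-(3-methoxy-4-triisopropylsilyloxyphenyl)propan-2-yl]oxy}dimethylsilane | C[C@H](O[Si](C)(C)C(C)(C)C)[C@@H](OC)c1ccc(O[Si](C(C)C)(C(C)C)C(C)C)c(OC)c1 | intermediate
10 | (1S,2S)-1-methoxy-1-(3-methoxy-4-triisopropylsilyloxyphenyl)propan-2-ol | C[C@H](O)[C@@H](OC)c1ccc(O[Si](C(C)C)(C(C)C)C(C)C)c(OC)c1 | intermediate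
11 | dimethyl squarate (3,4-dimethoxycyclobut-3-ene-1,2-dione) | COC1=C(OC)C(=O)C1=O | starting material
12 | lithium (1S,2S)-1-methoxy-1-(3-methoxy-4-triisopropylsilyloxyphenyl)propan-2-olate | C[C@H](O[Li])[C@@H](OC)c1ccc(O[Si](C(C)C)(C(C)C)C(C)C)c(OC)c1 | intermediate (not isolated)
13 | 3-methoxy-4-{[(1S,2S)-1-methoxy-1-(3-methoxy-4-triisopropylsilyloxyphenyl)propan-2-yl]oxy}cyclobut-3-ene-1,2-dione | COC1=C(O[C@@H](C)[C@@H](OC)c2ccc(O[Si](C(C)C)(C(C)C)C(C)C)c(OC)c2)C(=O)C1=O | intermediate
14 | 4-hydroxy-3-methoxy-2-{[(1S,2S)-1-methoxy-1-(3-methoxy-4-triisopropylsilyloxyphenyl)propan-2-yl]oxy}cyclobut-2-en-1-one (epimers at C4) | O=C1C(O[C@@H](C)[C@@H](OC)c2ccc(O[Si](C(C)C)(C(C)C)C(C)C)c(OC)c2)=C(OC)C1O | intermediate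
15 | 4-chloro-3-methoxy-2-{[(1S,2S)-1-methoxy-1-(3-methoxy-4-triisopropylsilyloxyphenyl)propan-2-yl]oxy}cyclobut-2-en-1-one (epimers at C4) | O=C1C(O[C@@H](C)[C@@H](OC)c2ccc(O[Si](C(C)C)(C(C)C)C(C)C)c(OC)c2)=C(OC)C1Cl | intermediate
16 | 2,3-dibromopropene | C=C(Br)CBr | starting material
17 | 2-bromopenta-1,4-diene | C=CCC(Br)=C | intermediate
18 | penta-1,4-dien-2-ylmagnesium bromide | C=CCC(=C)[Mg]Br | intermediate (not isolated)
19 | tributyl(penta-1,4-dien-2-yl)stannane | C=CCC(=C)[Sn](CCCC)(CCCC)CCCC | intermediate
20 | 3-methoxy-2-{[(1S,2S)-1-methoxy-1-(3-methoxy-4-triisopropylsilyloxyphenyl)propan-2-yl]oxy}-4-(penta-1,4-dien-2-yl)cyclobut-2-en-1-one (epimers at C4) | O=C1C(O[C@@H](C)[C@@H](OC)c2ccc(O[Si](C(C)C)(C(C)C)C(C)C)c(OC)c2)=C(OC)C1C(=C)CC=C | intermediate (not isolated)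
21 | (3E)-3-methoxy-2-{[(1S,2S)-1-methoxy-1-(3-methoxy-4-triisopropylsilyloxyphenyl)propan-2-yl]oxy}-5-methylideneocta-1,3,7-trien-1-one (dienylketene, dienyl group cis to the ketene carbon) | O=C=C(O[C@@H](C)[C@@H](OC)c1ccc(O[Si](C(C)C)(C(C)C)C(C)C)c(OC)c1)/C(OC)=C\C(=C)CC=C | intermediate (not isolated)
22 | 5-allyl-3-methoxy-2-{[(1S,2S)-1-methoxy-1-(3-methoxy-4-triisopropylsilyloxyphenyl)propan-2-yl]oxy}cyclohexa-2,4-dien-1-one | O=C1CC(CC=C)=CC(OC)=C1O[C@@H](C)[C@@H](OC)c2ccc(O[Si](C(C)C)(C(C)C)C(C)C)c(OC)c2 | intermediate (not isolated)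
23 | 5-allyl-3-methoxy-2-{[(1S,2S)-1-methoxy-1-(3-methoxy-4-triisopropylsilyloxyphenyl)propan-2-yl]oxy}phenol | C=CCc1cc(O)c(O[C@@H](C)[C@@H](OC)c2ccc(O[Si](C(C)C)(C(C)C)C(C)C)c(OC)c2)c(OC)c1 | intermediate
24 | {4-[(1S,2S)-2-(4-allyl-2,6-dimethoxyphenoxy)-1-methoxypropyl]-2-methoxyphenoxy}triisopropylsilane | C=CCc1cc(OC)c(O[C@@H](C)[C@@H](OC)c2ccc(O[Si](C(C)C)(C(C)C)C(C)C)c(OC)c2)c(OC)c1 | intermediate
25 | 4-[(1S,2S)-2-(4-allyl-2,6-dimethoxyphenoxy)-1-methoxypropyl]-2-methoxyphenol | C=CCc1cc(OC)c(O[C@@H](C)[C@@H](OC)c2ccc(O)c(OC)c2)c(OC)c1 | target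

**Step count**

Total: 15 steps. Longest linear sequence: 12 steps (steps 2–10 and 13–15, from ethyl (S)-lactate 3).

**Steps most likely to fail**

Step 9. The two squarate carbonyls are electronically almost equal, so hydride delivery may be poorly regioselective; attack next to the side-chain-bearing carbon would place O–C8 at a terminal instead of the central ring B oxygen. The fallback makes the reduction regiospecific; it sets out from 10 and 11 and comes back at 14. Dimethyl squarate 11 would be converted into its monoketal 2,3,4,4-tetramethoxycyclobut-2-en-1-one F1 (MeOSiMe3, Me3SiOTf cat., CH2Cl2, –78 °C → rt). Lithium alkoxide 12 would then exchange the one vinylogous-ester methoxy group of F1 (β to its single carbonyl, next to the ketal carbon) to give 2,4,4-trimethoxy-3-{[(1S,2S)-1-methoxy-1-(3-methoxy-4-triisopropylsilyloxyphenyl)propan-2-yl]oxy}cyclobut-2-en-1-one F2. Luche reduction (NaBH4, CeCl3·7H2O, MeOH, –40 °C) of the only carbonyl would give the allylic alcohol 2,4,4-trimethoxy-3-{[(1S,2S)-1-methoxy-1-(3-methoxy-4-triisopropylsilyloxyphenyl)propan-2-yl]oxy}cyclobut-2-en-1-ol F3. Brief ketal hydrolysis (oxalic acid on wet silica gel, CH2Cl2) would then give 14, because either hydration site of the dialkoxyallyl cation leads to the same constitution.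

Step 13. Transmetalation of the α-branched dienylstannane may be slow compared with decomposition of the dialkoxy-substituted oxocyclobutenylpalladium intermediate, or the ketene may be diverted before closure. The fallback gives up ring construction and forms the C8–O–C4' bond by SN2 chemistry with purchased ring B; it sets out from 10 and comes back at 24. Mitsunobu esterification of 10 with benzoic acid (PPh3, diisopropyl azodicarboxylate, THF, 0 °C → rt) would invert C8 to (1S,2R)-1-methoxy-1-(3-methoxy-4-triisopropylsilyloxyphenyl)propan-2-yl benzoate F4. Reductive ester cleavage (i-Bu2AlH, CH2Cl2, –78 °C) would give (1S,2R)-1-methoxy-1-(3-methoxy-4-triisopropylsilyloxyphenyl)propan-2-ol F5 without touching the aryl silyl ether. A second Mitsunobu reaction with commercial 4-allyl-2,6-dimethoxyphenol (PPh3, diisopropyl azodicarboxylate, toluene, 0 °C → rt) would invert C8 back to S and give 24; step 15 then follows unchanged.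

Step 10. The activated alcohol may ionize with loss of the side-chain alkoxy group, collapsing to a cyclobutenedione, or the chloride may decompose on isolation. The fallback replaces chloride by a carbonate leaving group; it sets out from 14 and comes back at 23. Acylation of 14 (ClCO2Me, pyridine, CH2Cl2, 0 °C) would give the allylic carbonate methyl {2-methoxy-3-[(1S,2S)-1-methoxy-1-(3-methoxy-4-triisopropylsilyloxyphenyl)propan-2-yl]oxy-4-oxocyclobut-2-en-1-yl} carbonate F6. With zerovalent palladium (Pd2(dba)3, tri(2-furyl)phosphine, dioxane, 50 °C) F6 should ionize with loss of CO2 (Tsuji–Trost ionization), the methoxide on palladium activating stannane 19 for transmetalation. Heating to 100 °C would then lead through 20, 21 and 22 to 23.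

**Further compounds**

F1 | step 9 | 2,3,4,4-tetramethoxycyclobut-2-en-1-one | COC1=C(OC)C(OC)(OC)C1=O
F2 | step 9 | 2,4,4-trimethoxy-3-{[(1S,2S)-1-methoxy-1-(3-methoxy-4-triisopropylsilyloxyphenyl)propan-2-yl]oxy}cyclobut-2-en-1-one | COC1=C(O[C@@H](C)[C@@H](OC)c2ccc(O[Si](C(C)C)(C(C)C)C(C)C)c(OC)c2)C(OC)(OC)C1=O
F3 | step 9 | 2,4,4-trimethoxy-3-{[(1S,2S)-1-methoxy-1-(3-methoxy-4-triisopropylsilyloxyphenyl)propan-2-yl]oxy}cyclobut-2-en-1-ol (epimers at C1) | COC1=C(O[C@@H](C)[C@@H](OC)c2ccc(O[Si](C(C)C)(C(C)C)C(C)C)c(OC)c2)C(OC)(OC)C1O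
F4 | step 13 | (1S,2R)-1-methoxy-1-(3-methoxy-4-triisopropylsilyloxyphenyl)propan-2-yl benzoate | C[C@@H](OC(=O)c1ccccc1)[C@@H](OC)c2ccc(O[Si](C(C)C)(C(C)C)C(C)C)c(OC)c2
F5 | step 13 | (1S,2R)-1-methoxy-1-(3-methoxy-4-triisopropylsilyloxyphenyl)propan-2-ol | C[C@@H](O)[C@@H](OC)c1ccc(O[Si](C(C)C)(C(C)C)C(C)C)c(OC)c1
F6 | step 10 | methyl {2-methoxy-3-[(1S,2S)-1-methoxy-1-(3-methoxy-4-triisopropylsilyloxyphenyl)propan-2-yl]oxy-4-oxocyclobut-2-en-1-yl} carbonate (epimers at C1) | O=C1C(O[C@@H](C)[C@@H](OC)c2ccc(O[Si](C(C)C)(C(C)C)C(C)C)c(OC)c2)=C(OC)C1OC(=O)OC
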